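**Strategy.** The cyclohexane ring is disconnected at C2–C3. Its carbons C4, C5 and C6, with three cis oxygens and the methyl branch on C4, are carbons 2 to 4 of a 2-C-methyl-talopyranoside, reached from methyl β-D-galactopyranoside. The key step, a mercury-catalysed Ferrier carbocyclization, converts the 6-deoxyhex-5-enopyranoside 10 into cyclohexanone 12 in one operation: it closes the carbocycle, forms C2–C3, sets the C3 carbinol trans to O4 and O5, and leaves a C1 ketone as the handle for the side chain. The precursor is a methyl glycoside with an exocyclic enol ether, an O3/O4 acetonide and a triethylsilyl ether on the tertiary oxygen, so that the new C3 hydroxyl is the only free one.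

Key step: step 7

**Remarks on the chemistry (conventions, corrections, assumptions)**
- Carbocycles carry target numbering: ring C1 (side chain), C2 (CH2), C3, C4 (methyl carbinol), C5, C6; chain C7 (bears the exocyclic CH2), C8, C9, C10, C11. β is the ring face of O4, O5 and O6; α is the other face. In this numbering the target is 1R,3S,4S,5S,6S,8S,10R with both esters Z.
- Atom bookkeeping of the key step: the ketone oxygen of 12 is delivered by water, and the former pyranose ring oxygen becomes the C3 hydroxyl.
- The ring closure of the key step is a 6-(enolendo)-exo-trig aldol, since both enolate carbons lie in the new ring.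
- The enol ether has no stereocentre at C5, so 10 is named systematically as an α-L-ribo-hex-5-enopyranoside; it is the 5,6-ene of the β-D-talo series.
- The tertiary hydroxyl is silylated before the key step, so it cannot add to the mercurinium ion or the keto group, and 12 then has a single free hydroxyl.
- Assumption: aldehyde 25 is made fresh from commercial alcohol 24; stannane 15, Comins' reagent, the (R)-CBS catalyst and the D-fructose-derived Shi ketone are bought.

**Route**

Step 1
Reactants: 1 methyl β-D-galactopyranoside; 2 2,2-dimethoxypropane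
Product: 4 methyl 3,4-O-isopropylidene-β-D-galactopyranoside, via 6-O-(2-methoxyprop-2-yl) mixed acetal 3 (not isolated)
Conditions: 2 (excess), CSA (cat.), acetone, rt; Et3N; then MeOH/H2O (10:1), 60 °C
Reagents that add atoms: 2,2-dimethoxypropane COC(C)(C)OC
Why: Acid-catalysed transketalisation (acetonide protection) should place the ketal on the only cis-vicinal diol, O3/O4, as the favoured cis-fused dioxolane, and the labile mixed acetal on O6 is cleaved in warm aqueous methanol.

Step 2
Reactants: 4 methyl 3,4-O-isopropylidene-β-D-galactopyranoside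
Product: 5 methyl 6-deoxy-6-iodo-3,4-O-isopropylidene-β-D-galactopyranoside
Conditions: I2, PPh3, imidazole, toluene, 70 °C
Reagents that add atoms: iodine II
Why: Garegg–Samuelsson iodination (Appel type) should convert the primary C6 hydroxyl selectively, because the alkoxyphosphonium ion forms and is displaced far faster at the primary than at the secondary 2-position.

Step 3
Reactants: 5 methyl 6-deoxy-6-iodo-3,4-O-isopropylidene-β-D-galactopyranoside
Product: 6 methyl 6-deoxy-6-iodo-3,4-O-isopropylidene-β-D-lyxo-hexopyranosid-2-ulose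
Conditions: Dess–Martin periodinane, NaHCO3, CH2Cl2, rt
Reagents that add atoms: none
Why: Dess–Martin oxidation of the only free hydroxyl should give the 2-ulose under buffered conditions that neither epimerise C3 nor touch the iodide.

Step 4
Reactants: 6 methyl 6-deoxy-6-iodo-3,4-O-isopropylidene-β-D-lyxo-hexopyranosid-2-ulose; 7 methylmagnesium bromide
Product: 8 methyl 6-deoxy-6-iodo-3,4-O-isopropylidene-2-C-methyl-β-D-talopyranoside
Conditions: MeMgBr (1.5 equiv), THF, −78 °C; aq. NH4Cl
Reagents that add atoms: methylmagnesium bromide C[Mg]Br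
Why: Grignard 1,2-addition should occur from the α face, because the axial O4 of the cis-fused acetonide blocks the axial approach from the β face and the β-glycoside leaves the α face open; the new tertiary hydroxyl is then axial and cis to O3 and O4 (talo), which sets target C4.

Step 5
Reactants: 8 methyl 6-deoxy-6-iodo-3,4-O-isopropylidene-2-C-methyl-β-D-talopyranoside
Product: 9 methyl 6-deoxy-6-iodo-3,4-O-isopropylidene-2-C-methyl-2-O-triethylsilyl-β-D-talopyranoside
Conditions: Et3SiOTf, 2,6-lutidine, CH2Cl2, −78 → 0 °C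
Reagents that add atoms: triethylsilyl trifluoromethanesulfonate CC[Si](CC)(CC)OS(=O)(=O)C(F)(F)F
Why: Silylation with a silyl triflate and a hindered pyridine base is the standard way to cap a tertiary alcohol, and at low temperature the glycoside, acetonide and iodide should be left alone.

Step 6
Reactants: 9 methyl 6-deoxy-6-iodo-3,4-O-isopropylidene-2-C-methyl-2-O-triethylsilyl-β-D-talopyranoside
Product: 10 methyl 6-deoxy-3,4-O-isopropylidene-2-C-methyl-2-O-triethylsilyl-α-L-ribo-hex-5-enopyranoside
Conditions: KOt-Bu, THF, 0 °C → rt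
Reagents that add atoms: none
Why: E2 dehydroiodination of the primary iodide (H5 is activated by the ring oxygen and can reach the anti arrangement) should give the exocyclic enol ether, with no free hydroxyl left to compete by alkylation.

Step 7
Reactants: 10 methyl 6-deoxy-3,4-O-isopropylidene-2-C-methyl-2-O-triethylsilyl-α-L-ribo-hex-5-enopyranoside
Product: 12 3α-hydroxy-5β,6β-(isopropylidenedioxy)-4α-methyl-4β-(triethylsilyloxy)cyclohexan-1-one, via mercurated keto-aldehyde 11 (not isolated)
Conditions: Hg(OCOCF3)2 (5 mol %), acetone/H2O (4:1), 0 °C → rt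
Reagents that add atoms: water O
Why: Divalent mercury adds together with water across the exocyclic enol ether, the hemiketal opens and the anomeric hemiacetal loses methanol to give the α-mercurio 1,5-keto-aldehyde 11, whose mercury enolate carbon (ring C2) adds to the aldehyde (ring C3) and releases the catalyst. The closest known reaction type is the Ferrier carbocyclization of 6-deoxyhex-5-enopyranosides with catalytic Hg(OCOCF3)2. The six-membered ring closes by a 6-(enolendo)-exo-trig aldol. The one new stereocentre, C3, should be set in a chair transition state that keeps the pyranoside substituents in place (C4 methyl and O5 equatorial) and turns the aldehyde C=O anti to the axial C4–OSiEt3 bond and toward mercury, so the hydroxyl ends axial on the α face, trans to O4 and O5. The step needs this trans relationship for the later epoxide closure and needs chemoselectivity for the enol ether; the centres C4 to C6 are not touched, the aldehyde has no α-hydrogen, and the silyl ether and acetonide should tolerate the nearly neutral medium.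

Step 8
Reactants: 12 3α-hydroxy-5β,6β-(isopropylidenedioxy)-4α-methyl-4β-(triethylsilyloxy)cyclohexan-1-one
Product: 13 5β,6β-(isopropylidenedioxy)-4α-methyl-3α,4β-bis(triethylsilyloxy)cyclohexan-1-one
Conditions: Et3SiCl, imidazole, DMF, 0 °C → rt
Reagents that add atoms: chlorotriethylsilane CC[Si](Cl)(CC)CC
Why: Silylation of the single secondary hydroxyl with the silyl chloride and imidazole is mild enough to avoid β-elimination of the β-hydroxy ketone.

Step 9
Reactants: 13 5β,6β-(isopropylidenedioxy)-4α-methyl-3α,4β-bis(triethylsilyloxy)cyclohexan-1-one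
Product: 14 5β,6β-(isopropylidenedioxy)-4α-methyl-3α,4β-bis(triethylsilyloxy)cyclohex-1-en-1-yl trifluoromethanesulfonate
Conditions: KN(SiMe3)2, THF, −78 °C; then Comins' reagent, −78 °C
Reagents that add atoms: N-(5-chloropyridin-2-yl)bis(trifluoromethanesulfonimide) O=S(=O)(N(c1ccc(Cl)cn1)S(=O)(=O)C(F)(F)F)C(F)(F)F
Why: Kinetic enolisation should take the C2 methylene and not the alkoxy-substituted C6 methine, and O-triflation at −78 °C (enol triflate formation) traps the β-silyloxy enolate before it can eliminate.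

Step 10
Reactants: 14 5β,6β-(isopropylidenedioxy)-4α-methyl-3α,4β-bis(triethylsilyloxy)cyclohex-1-en-1-yl trifluoromethanesulfonate; 15 tributyl(1-ethoxyvinyl)stannane
Product: 17 1-acetyl-3α-hydroxy-5β,6β-(isopropylidenedioxy)-4α-methyl-4β-(triethylsilyloxy)cyclohex-1-ene, via 1-ethoxyvinyl diene 16 (not isolated)
Conditions: Pd(PPh3)4 (5 mol %), LiCl, THF, 65 °C; then 0.5 M HCl, THF, 0 °C → rt
Reagents that add atoms: tributyl(1-ethoxyvinyl)stannane CCCC[Sn](CCCC)(CCCC)C(=C)OCC; water O
Why: Stille coupling of the enol triflate (zerovalent palladium, chloride-assisted) installs C7 and its future methylene carbon as a masked acetyl group; dilute acid then hydrolyses the enol ether and should remove the secondary allylic silyl ether much faster than the tertiary silyl ether or the acetonide.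

Step 11
Reactants: 17 1-acetyl-3α-hydroxy-5β,6β-(isopropylidenedioxy)-4α-methyl-4β-(triethylsilyloxy)cyclohex-1-ene
Product: 18 1β-acetyl-3α-hydroxy-5β,6β-(isopropylidenedioxy)-4α-methyl-4β-(triethylsilyloxy)cyclohexane
Conditions: [Ir(cod)(PCy3)(py)]PF6 (5 mol %), H2 (1 atm), CH2Cl2, rt
Reagents that add atoms: none
Why: In this hydroxyl-directed hydrogenation the only free hydroxyl (C3, α face) binds the cationic iridium and should deliver H2 to the α face of C1=C2, so the acetyl group ends on the β face, cis to O6, which sets C1.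

Step 12
Reactants: 18 1β-acetyl-3α-hydroxy-5β,6β-(isopropylidenedioxy)-4α-methyl-4β-(triethylsilyloxy)cyclohexane
Product: 19 1β-acetyl-5β,6β-(isopropylidenedioxy)-3α-(methanesulfonyloxy)-4α-methyl-4β-(triethylsilyloxy)cyclohexane
Conditions: MsCl, Et3N, CH2Cl2, 0 °C
Reagents that add atoms: methanesulfonyl chloride CS(=O)(=O)Cl
Why: Mesylation through the small sulfene intermediate should reach the hindered C3 hydroxyl, and C3 is no longer β to a ring ketone, so elimination is not a concern.

Step 13
Reactants: 19 1β-acetyl-5β,6β-(isopropylidenedioxy)-3α-(methanesulfonyloxy)-4α-methyl-4β-(triethylsilyloxy)cyclohexane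
Product: 21 1β-acetyl-3β,4β-epoxy-5β,6β-(isopropylidenedioxy)-4α-methylcyclohexane, via hydroxy mesylate 20 (not isolated)
Conditions: HF·pyridine, pyridine/THF, 0 °C → rt; then K2CO3, MeOH, 0 °C
Reagents that add atoms: none
Why: Fluoride frees the tertiary hydroxyl, and carbonate then closes the epoxide by intramolecular SN2 from the trans-diaxial arrangement, which inverts C3 and puts the epoxide oxygen on the β face.

Step 14
Reactants: 21 1β-acetyl-3β,4β-epoxy-5β,6β-(isopropylidenedioxy)-4α-methylcyclohexane
Product: 22 1-[3β,4β-epoxy-5β,6β-(isopropylidenedioxy)-4α-methylcyclohex-1β-yl]vinyl trifluoromethanesulfonate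
Conditions: KN(SiMe3)2, THF, −78 °C; then Comins' reagent, −78 → −40 °C
Reagents that add atoms: N-(5-chloropyridin-2-yl)bis(trifluoromethanesulfonimide) O=S(=O)(N(c1ccc(Cl)cn1)S(=O)(=O)C(F)(F)F)C(F)(F)F
Why: Kinetic deprotonation of the methyl ketone at the methyl group (not at the C1 methine) and O-triflation should give the terminal vinyl triflate, with C1 untouched and the epoxide and acetonide inert to the amide base at low temperature.

Step 15
Reactants: 22 1-[3β,4β-epoxy-5β,6β-(isopropylidenedioxy)-4α-methylcyclohex-1β-yl]vinyl trifluoromethanesulfonate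
Product: 23 1-[3α-chloro-4β-hydroxy-5β,6β-(isopropylidenedioxy)-4α-methylcyclohex-1β-yl]vinyl trifluoromethanesulfonate
Conditions: LiCl, AcOH, THF, rt → 40 °C
Reagents that add atoms: lithium chloride [Li+].[Cl-]
Why: Halohydrin formation by SN2 opening should occur at the secondary C3 from the α face (trans-diaxial, Fürst–Plattner), since C4 is tertiary, shielded and deactivated by the neighbouring C5–O bond; Cl ends on the α face, so C3 has net retention over steps 13 and 15.

Step 16
Reactants: 24 4-methylpent-3-en-1-ol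
Product: 25 4-methylpent-3-enal
Conditions: Dess–Martin periodinane, NaHCO3, CH2Cl2, 0 °C; used at once
Reagents that add atoms: none
Why: Buffered Dess–Martin oxidation should give the β,γ-unsaturated aldehyde without moving the double bond into conjugation, provided it is used immediately.

Step 17
Reactants: 23 1-[3α-chloro-4β-hydroxy-5β,6β-(isopropylidenedioxy)-4α-methylcyclohex-1β-yl]vinyl trifluoromethanesulfonate; 25 4-methylpent-3-enal
Product: 26 2-[3α-chloro-4β-hydroxy-5β,6β-(isopropylidenedioxy)-4α-methylcyclohex-1β-yl]-6-methylhepta-1,5-dien-3-ol (both C8 epimers)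
Conditions: CrCl2 (6 equiv), NiCl2 (1 mol %), DMF, rt
Reagents that add atoms: 4-methylpent-3-enal CC(C)=CCC=O
Why: In the Nozaki–Hiyama–Kishi coupling nickel activates the vinyl triflate, the vinyl group passes to trivalent chromium and adds only to the aldehyde, forming C7–C8 under neutral conditions that the chlorohydrin, acetonide and free tertiary hydroxyl should tolerate.

Step 18
Reactants: 26 2-[3α-chloro-4β-hydroxy-5β,6β-(isopropylidenedioxy)-4α-methylcyclohex-1β-yl]-6-methylhepta-1,5-dien-3-ol (both C8 epimers)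
Product: 27 2-[3α-chloro-4β-hydroxy-5β,6β-(isopropylidenedioxy)-4α-methylcyclohex-1β-yl]-6-methylhepta-1,5-dien-3-one
Conditions: Dess–Martin periodinane, NaHCO3, CH2Cl2, 0 °C; used without delay
Reagents that add atoms: none
Why: Dess–Martin oxidation merges both C8 epimers into one α-methylene ketone, leaves the tertiary hydroxyl alone, and is neutral enough that neither double bond should migrate.

Step 19
Reactants: 27 2-[3α-chloro-4β-hydroxy-5β,6β-(isopropylidenedioxy)-4α-methylcyclohex-1β-yl]-6-methylhepta-1,5-dien-3-one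
Product: 28 (3S)-2-[3α-chloro-4β-hydroxy-5β,6β-(isopropylidenedioxy)-4α-methylcyclohex-1β-yl]-6-methylhepta-1,5-dien-3-ol (8S in target numbering)
Conditions: (R)-2-methyl-CBS-oxazaborolidine (0.5 equiv), catecholborane, toluene, −78 °C; MeOH quench
Reagents that add atoms: none
Why: In the Corey–Bakshi–Shibata reduction the α-branched vinyl group (C7) acts as the large substituent and the C9 methylene as the small one, so the (R)-catalyst should deliver hydride to give the 8S alcohol by reagent control, as a 1,2-reduction at low temperature.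

Step 20
Reactants: 28 (3S)-2-[3α-chloro-4β-hydroxy-5β,6β-(isopropylidenedioxy)-4α-methylcyclohex-1β-yl]-6-methylhepta-1,5-dien-3-ol
Product: 29 (3S)-2-[3α-chloro-4β,5β,6β-trihydroxy-4α-methylcyclohex-1β-yl]-6-methylhepta-1,5-dien-3-ol
Conditions: AcOH/H2O (4:1), 50 °C
Reagents that add atoms: none
Why: Mild acid hydrolysis of the cis-fused acetonide should free O5 and O6 without ionising the allylic alcohol or hydrating the trisubstituted alkene.

Step 21
Reactants: 29 (3S)-2-[3α-chloro-4β,5β,6β-trihydroxy-4α-methylcyclohex-1β-yl]-6-methylhepta-1,5-dien-3-ol; 30 angelic acid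
Product: 33 5,8-di-O-angeloyl derivative of 29 with free 4-OH and 6-OH (the target lacking only the epoxide oxygen), via 4,6-O-phenylboronate 31 (not isolated), via boronate diangelate 32 (not isolated)
Conditions: PhB(OH)2 (1.05 equiv), toluene, 4 Å molecular sieves, rt; then 30, 2,4,6-Cl3C6H2COCl, Et3N (premixed in toluene), 80 °C; then propane-1,3-diol, rt
Reagents that add atoms: angelic acid C/C=C(/C)C(=O)O; phenylboronic acid OB(O)c1ccccc1 (its atoms are held only in 31 and 32)
Why: Phenylboronic acid should bridge the two axial, 1,3-cis oxygens O4 and O6 as a six-membered boronate, as it does in all-cis pyranoside triols, so only the equatorial C5 hydroxyl and the C8 hydroxyl are esterified by the mixed anhydride (Yamaguchi-type esterification without DMAP, which keeps the Z geometry); diol exchange then removes boron.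

Step 22
Reactants: 33 5,8-di-O-angeloyl derivative of 29 with free 4-OH and 6-OH
Product: 34 CNP0158207.1 (target)
Conditions: D-fructose-derived Shi ketone (3 equiv, in portions), KHSO5 (as Oxone), NaHCO3 (pH about 8), MeCN/aq. Na2EDTA, 0 °C
Reagents that add atoms: potassium peroxymonosulfate [K+].OOS(=O)(=O)[O-]
Why: In the Shi asymmetric epoxidation the chiral dioxirane should attack only the electron-rich trisubstituted C10=C11 alkene and give the 10R epoxide by reagent control; the 1,1-disubstituted alkene and the angelates are far less reactive, and the nearly neutral pH spares the chlorohydrin and the esters.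

**Compound list**

1 | methyl β-D-galactopyranoside | CO[C@@H]1O[C@H](CO)[C@H](O)[C@H](O)[C@H]1O | starting material
2 | 2,2-dimethoxypropane | COC(C)(C)OC | starting material
3 | methyl 3,4-O-isopropylidene-6-O-(2-methoxyprop-2-yl)-β-D-galactopyranoside (formed in the flask) | COC(C)(C)OC[C@H]1O[C@@H](OC)[C@H](O)[C@H]2OC(C)(C)O[C@@H]12 | intermediate
4 | methyl 3,4-O-isopropylidene-β-D-galactopyranoside | OC[C@H]1O[C@@H](OC)[C@H](O)[C@H]2OC(C)(C)O[C@@H]12 | intermediate
5 | methyl 6-deoxy-6-iodo-3,4-O-isopropylidene-β-D-galactopyranoside | IC[C@H]1O[C@@H](OC)[C@H](O)[C@H]2OC(C)(C)O[C@@H]12 | intermediate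
6 | methyl 6-deoxy-6-iodo-3,4-O-isopropylidene-β-D-lyxo-hexopyranosid-2-ulose | IC[C@H]1O[C@@H](OC)C(=O)[C@H]2OC(C)(C)O[C@@H]12 | intermediate
7 | methylmagnesium bromide | C[Mg]Br | starting material
8 | methyl 6-deoxy-6-iodo-3,4-O-isopropylidene-2-C-methyl-β-D-talopyranoside | IC[C@H]1O[C@@H](OC)[C@@](C)(O)[C@H]2OC(C)(C)O[C@@H]12 | intermediate
9 | methyl 6-deoxy-6-iodo-3,4-O-isopropylidene-2-C-methyl-2-O-triethylsilyl-β-D-talopyranoside | IC[C@H]1O[C@@H](OC)[C@@](C)(O[Si](CC)(CC)CC)[C@H]2OC(C)(C)O[C@@H]12 | intermediate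
10 | methyl 6-deoxy-3,4-O-isopropylidene-2-C-methyl-2-O-triethylsilyl-α-L-ribo-hex-5-enopyranoside (5,6-ene of the β-D-talo series; OMe, O2, O3 and O4 on one face) | C=C1O[C@@H](OC)[C@@](C)(O[Si](CC)(CC)CC)[C@H]2OC(C)(C)O[C@@H]12 | intermediate
11 | open-chain 6-(trifluoroacetoxymercurio) 1,5-keto-aldehyde from 10 (formed in the flask) | O=C[C@@](C)(O[Si](CC)(CC)CC)[C@H]1OC(C)(C)O[C@H]1C(=O)C[Hg]OC(=O)C(F)(F)F | intermediate
12 | 3α-hydroxy-5β,6β-(isopropylidenedioxy)-4α-methyl-4β-(triethylsilyloxy)cyclohexan-1-one | O=C1C[C@H](O)[C@@](C)(O[Si](CC)(CC)CC)[C@H]2OC(C)(C)O[C@@H]12 | intermediate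
13 | 5β,6β-(isopropylidenedioxy)-4α-methyl-3α,4β-bis(triethylsilyloxy)cyclohexan-1-one | O=C1C[C@H](O[Si](CC)(CC)CC)[C@@](C)(O[Si](CC)(CC)CC)[C@H]2OC(C)(C)O[C@@H]12 | intermediate
14 | 5β,6β-(isopropylidenedioxy)-4α-methyl-3α,4β-bis(triethylsilyloxy)cyclohex-1-en-1-yl trifluoromethanesulfonate | FC(F)(F)S(=O)(=O)OC1=C[C@H](O[Si](CC)(CC)CC)[C@@](C)(O[Si](CC)(CC)CC)[C@H]2OC(C)(C)O[C@@H]12 | intermediate
15 | tributyl(1-ethoxyvinyl)stannane | CCCC[Sn](CCCC)(CCCC)C(=C)OCC | starting material
16 | 1-(1-ethoxyvinyl)-5β,6β-(isopropylidenedioxy)-4α-methyl-3α,4β-bis(triethylsilyloxy)cyclohex-1-ene (formed in the flask) | C=C(OCC)C1=C[C@H](O[Si](CC)(CC)CC)[C@@](C)(O[Si](CC)(CC)CC)[C@H]2OC(C)(C)O[C@@H]12 | intermediate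
17 | 1-acetyl-3α-hydroxy-5β,6β-(isopropylidenedioxy)-4α-methyl-4β-(triethylsilyloxy)cyclohex-1-ene | CC(=O)C1=C[C@H](O)[C@@](C)(O[Si](CC)(CC)CC)[C@H]2OC(C)(C)O[C@@H]12 | intermediate
18 | 1β-acetyl-3α-hydroxy-5β,6β-(isopropylidenedioxy)-4α-methyl-4β-(triethylsilyloxy)cyclohexane | CC(=O)[C@H]1C[C@H](O)[C@@](C)(O[Si](CC)(CC)CC)[C@H]2OC(C)(C)O[C@@H]12 | intermediate
19 | 1β-acetyl-5β,6β-(isopropylidenedioxy)-3α-(methanesulfonyloxy)-4α-methyl-4β-(triethylsilyloxy)cyclohexane | CC(=O)[C@H]1C[C@H](OS(C)(=O)=O)[C@@](C)(O[Si](CC)(CC)CC)[C@H]2OC(C)(C)O[C@@H]12 | intermediate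
20 | 1β-acetyl-4β-hydroxy-5β,6β-(isopropylidenedioxy)-3α-(methanesulfonyloxy)-4α-methylcyclohexane (formed in the flask) | CC(=O)[C@H]1C[C@H](OS(C)(=O)=O)[C@@](C)(O)[C@H]2OC(C)(C)O[C@@H]12 | intermediate
21 | 1β-acetyl-3β,4β-epoxy-5β,6β-(isopropylidenedioxy)-4α-methylcyclohexane | CC(=O)[C@H]1C[C@H]3O[C@@]3(C)[C@H]2OC(C)(C)O[C@@H]12 | intermediate
22 | 1-[3β,4β-epoxy-5β,6β-(isopropylidenedioxy)-4α-methylcyclohex-1β-yl]vinyl trifluoromethanesulfonate | C=C(OS(=O)(=O)C(F)(F)F)[C@H]1C[C@H]3O[C@@]3(C)[C@H]2OC(C)(C)O[C@@H]12 | intermediate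
23 | 1-[3α-chloro-4β-hydroxy-5β,6β-(isopropylidenedioxy)-4α-methylcyclohex-1β-yl]vinyl trifluoromethanesulfonate | C=C(OS(=O)(=O)C(F)(F)F)[C@H]1C[C@H](Cl)[C@@](C)(O)[C@H]2OC(C)(C)O[C@@H]12 | intermediate
24 | 4-methylpent-3-en-1-ol | CC(C)=CCCO | starting material
25 | 4-methylpent-3-enal | CC(C)=CCC=O | intermediate
26 | 2-[3α-chloro-4β-hydroxy-5β,6β-(isopropylidenedioxy)-4α-methylcyclohex-1β-yl]-6-methylhepta-1,5-dien-3-ol (both C8 epimers) | C=C(C(O)CC=C(C)C)[C@H]1C[C@H](Cl)[C@@](C)(O)[C@H]2OC(C)(C)O[C@@H]12 | intermediate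
27 | 2-[3α-chloro-4β-hydroxy-5β,6β-(isopropylidenedioxy)-4α-methylcyclohex-1β-yl]-6-methylhepta-1,5-dien-3-one | C=C(C(=O)CC=C(C)C)[C@H]1C[C@H](Cl)[C@@](C)(O)[C@H]2OC(C)(C)O[C@@H]12 | intermediate
28 | (3S)-2-[3α-chloro-4β-hydroxy-5β,6β-(isopropylidenedioxy)-4α-methylcyclohex-1β-yl]-6-methylhepta-1,5-dien-3-ol | C=C([C@H](CC=C(C)C)O)[C@H]1C[C@H](Cl)[C@@](C)(O)[C@H]2OC(C)(C)O[C@@H]12 | intermediate
29 | (3S)-2-[3α-chloro-4β,5β,6β-trihydroxy-4α-methylcyclohex-1β-yl]-6-methylhepta-1,5-dien-3-ol | C=C([C@H](CC=C(C)C)O)[C@H]1C[C@H](Cl)[C@@](C)(O)[C@@H](O)[C@H]1O | intermediate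
30 | angelic acid, (Z)-2-methylbut-2-enoic acid | C/C=C(/C)C(=O)O | starting material
31 | 4,6-O-phenylboronate of 29 with free 5-OH and 8-OH (formed in the flask) | C=C([C@H](CC=C(C)C)O)[C@H]1C[C@H](Cl)[C@@]2(C)OB(c3ccccc3)O[C@@H]1[C@@H]2O | intermediate
32 | 5,8-di-O-angeloyl 4,6-O-phenylboronate (formed in the flask) | C=C([C@H](CC=C(C)C)OC(=O)/C(C)=C\C)[C@H]1C[C@H](Cl)[C@@]2(C)OB(c3ccccc3)O[C@@H]1[C@@H]2OC(=O)/C(C)=C\C | intermediate
33 | 5,8-di-O-angeloyl derivative of 29 with free 4-OH and 6-OH | C=C([C@H](CC=C(C)C)OC(=O)/C(C)=C\C)[C@H]1C[C@H](Cl)[C@@](C)(O)[C@@H](OC(=O)/C(C)=C\C)[C@H]1O | intermediate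
34 | CNP0158207.1: ring 1R,3S,4S,5S,6S with 3α-Cl, 4β-OH, 4α-CH3, 5β-angelate, 6β-OH; chain on C1β with C7=CH2, (8S)-angelate and (10R)-10,11-epoxide | C=C([C@H](C[C@H]1OC1(C)C)OC(=O)/C(C)=C\C)[C@H]1C[C@H](Cl)[C@@](C)(O)[C@@H](OC(=O)/C(C)=C\C)[C@H]1O | target

**Count and risks**

Total steps: 22. Longest linear sequence: 21 steps (steps 1 to 15 and 17 to 22); step 16 is a one-step side branch.

The three steps most likely to fail:

1. Step 7 (key step). The aldol closure may show poor facial selectivity at C3, the ketol may lose water to the enone, or the trifluoroacetic acid released may strip the silyl ether or the acetonide. The fallback sets out from iodide 9 and comes back at ketol 12, and makes the same C2–C3 bond by a stepwise route without mercury. Zinc (activated Zn, THF/H2O, 40 °C, ultrasound) fragments 9 reductively (Bernet–Vasella reaction) to 5,6-dideoxy-3,4-O-isopropylidene-2-C-methyl-2-O-triethylsilyl-L-ribo-hex-5-enose F1. Wacker oxidation (PdCl2 cat., CuCl, O2, DMF/H2O) turns the terminal alkene into the methyl ketone, giving 6-deoxy-3,4-O-isopropylidene-2-C-methyl-2-O-triethylsilyl-L-ribo-hexos-5-ulose F2. An amine-catalysed intramolecular aldol (L-proline or its enantiomer, DMSO, rt) then closes the ring to 12, with C3 under catalyst and equilibrium control instead of the mercury enolate geometry.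

2. Step 15. Chloride may enter at the tertiary C4 through an opening with carbocation character, or acetate may compete with chloride. The fallback sets out from epoxide 22 and comes back at chlorohydrin 23, and takes the regiochemistry out of the epoxide opening altogether. Reductive deoxygenation (NaI, Zn, AcOH/NaOAc, rt; both regioisomeric iodohydrins converge) gives 1-[5β,6β-(isopropylidenedioxy)-4-methylcyclohex-3-en-1β-yl]vinyl trifluoromethanesulfonate F3. N-Chlorosuccinimide in acetone/H2O (0 °C) should then add Cl+ to the α face, anti to the acetonide and the C1 substituent, and water opens the chloronium ion at the tertiary C4 (Markovnikov, anti addition), which places Cl at C3α and OH at C4β as in 23.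

3. Step 21. O5 and O6 may be differentiated incompletely if the boronate shifts to a five-membered cis-1,2 ester; the flanked C5 hydroxyl may acylate slowly; and the angeloyl group may isomerise from Z to E under forcing conditions. The fallback sets out from 28 and comes back at 33, and esterifies the two positions one after the other. With the acetonide still in place, the mixed anhydride of 30 (2,4,6-Cl3C6H2COCl, Et3N, toluene, 60 °C) can only acylate the C8 hydroxyl, giving the 8-O-angeloyl acetonide F4. AcOH/H2O (4:1, 50 °C) gives the 8-O-angeloyl 4,5,6-triol F5. Bu2SnO (MeOH/toluene, reflux) forms the 5,6-O-dibutylstannylene acetal F6, which activates the equatorial O5 for acylation by the same mixed anhydride at rt and so leads to 33.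

**Further compounds**

F1 | step 7 | 5,6-dideoxy-3,4-O-isopropylidene-2-C-methyl-2-O-triethylsilyl-L-ribo-hex-5-enose | O=C[C@@](C)(O[Si](CC)(CC)CC)[C@H]1OC(C)(C)O[C@H]1C=C
F2 | step 7 | 6-deoxy-3,4-O-isopropylidene-2-C-methyl-2-O-triethylsilyl-L-ribo-hexos-5-ulose | O=C[C@@](C)(O[Si](CC)(CC)CC)[C@H]1OC(C)(C)O[C@H]1C(C)=O
F3 | step 15 | 1-[5β,6β-(isopropylidenedioxy)-4-methylcyclohex-3-en-1β-yl]vinyl trifluoromethanesulfonate | C=C(OS(=O)(=O)C(F)(F)F)[C@H]1CC=C(C)[C@H]2OC(C)(C)O[C@@H]12
F4 | step 21 | 8-O-angeloyl derivative of 28 | C=C([C@H](CC=C(C)C)OC(=O)/C(C)=C\C)[C@H]1C[C@H](Cl)[C@@](C)(O)[C@H]2OC(C)(C)O[C@@H]12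
F5 | step 21 | 8-O-angeloyl derivative of 29 (4,5,6-triol) | C=C([C@H](CC=C(C)C)OC(=O)/C(C)=C\C)[C@H]1C[C@H](Cl)[C@@](C)(O)[C@@H](O)[C@H]1O
F6 | step 21 | 5,6-O-dibutylstannylene acetal of F5 | C=C([C@H](CC=C(C)C)OC(=O)/C(C)=C\C)[C@H]1C[C@H](Cl)[C@@](C)(O)[C@H]2O[Sn](CCCC)(CCCC)O[C@@H]12
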